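**Retrosynthetic overview**

1. The target comes from N-Boc ketal macrocycle 31 by acid deprotection. The 20-membered ring is closed last by an intramolecular Horner–Wadsworth–Emmons olefination that forms the C9b–CH=CH–C(O)N unit. The aryl C8–CH=CH bond comes from a Heck reaction of an aryl bromide with the acrylamide end of spermidine fragment 28, which is made separately in five steps.
2. The C9b aldehyde derives from a C9b ester and the saturated C1–C2 bond from an enone, which leads back to tricyclic enone ester 15.
3. Key disconnection of 15: bonds C4–C4a and C1–C9b, that is the whole six-membered carbocycle, back to 3-ethoxycyclobutanone 12 (a four-membered ring expanded by two atoms) and benzofuran-3-carboxylate 8, whose furan ring is dearomatised. Both stereocentres arise here under control of an 8-phenylmenthyl ester.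
4. Enabling feature: the C4a–C9b bond shared by the carbocycle and the dihydrofuran ring is a former benzofuran C2=C3 bond, polarised by O5 on C4a (donor) and the acyl carbon on C9b (acceptor). The C3 ketone lies 1,3 to C4a–O5 and 1,3 to C1, which is the pattern of a ring-opened 3-alkoxycyclobutanone (enolate carbon C4, oxocarbenium carbon C1).
5. Ring order: benzene and furan rings (from 5-bromosalicylaldehyde), then the carbocycle by ring expansion, then the macrocycle.

Key step: step 5

Assumption: the face shielded by the (−)-8-phenylmenthyl ester in step 5 is taken from the stacking model of Lewis acid-bound 8-phenylmenthyl enoates; should the other diastereomer predominate, the enantiomeric auxiliary would be used, and in either case the diastereomers are separated after step 6.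

**Route**

Step 1
Reactants: 1 5-bromo-2-hydroxybenzaldehyde; 2 ethyl diazoacetate
Product: 4 ethyl 5-bromobenzofuran-3-carboxylate, via hemiacetal 3 (not isolated)
Conditions: HBF4·OEt2 (10 mol%), CH2Cl2, rt; then conc. H2SO4, rt
Reagents that add atoms: none
Why: Acid-catalysed addition of the diazo ester to the aldehyde with 1,2-aryl shift should give the 3-hydroxy-2-arylacrylate, which closes to hemiacetal 3 and is dehydrated to the benzofuran (known one-pot benzofuran-3-carboxylate synthesis from salicylaldehydes).

Step 2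
Reactants: 4 ethyl 5-bromobenzofuran-3-carboxylate
Product: 5 5-bromobenzofuran-3-carboxylic acid
Conditions: LiOH·H2O, THF/H2O, rt; then 1 M HCl
Reagents that add atoms: lithium hydroxide, [Li+].[OH-]
Why: Ester saponification by acyl–oxygen cleavage, mild enough to leave the heteroaryl ring and the aryl bromide untouched.

Step 3
Reactants: 5 5-bromobenzofuran-3-carboxylic acid; 6 (−)-8-phenylmenthol
Product: 8 (1R,2S,5R)-8-phenylmenthyl 5-bromobenzofuran-3-carboxylate, via acid chloride 7 (not isolated)
Conditions: (COCl)2, DMF (cat.), CH2Cl2, 0 °C to rt, evaporation; then 6, pyridine, DMAP (cat.), CH2Cl2, rt to 40 °C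
Reagents that add atoms: none
Why: Acylation of the hindered secondary alcohol by the aroyl chloride under nucleophilic catalysis installs the auxiliary without touching its three stereocentres.

Step 4
Reactants: 9 acetyl chloride; 10 ethyl vinyl ether
Product: 12 3-ethoxycyclobutan-1-one, via ketene 11 (not isolated)
Conditions: Et3N, excess 10, MeCN, rt to 40 °C
Reagents that add atoms: none
Why: Ketene formed by dehydrochlorination should undergo thermal [2+2] cycloaddition with the enol ether, the carbonyl carbon bonding to the unsubstituted alkene terminus so that the ethoxy group ends up 1,3 to the ketone (known route to 3-alkoxycyclobutanones).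

Step 5
Reactants: 8 (1R,2S,5R)-8-phenylmenthyl 5-bromobenzofuran-3-carboxylate; 12 3-ethoxycyclobutan-1-one
Product: 15 8-phenylmenthyl (4aR,9bS)-8-bromo-3-oxo-3,4,4a,9b-tetrahydrodibenzo[b,d]furan-9b-carboxylate, via zwitterion 13 (not isolated), via ethoxy ketone 14 (not isolated)
Conditions: TiCl4 (3 equiv), 12 (2.5 equiv, slow addition), CH2Cl2, −78 to −20 °C, then 0 °C; pH 7 phosphate buffer quench
Reagents that add atoms: none
Why: Proposed new method: TiCl4 should open 12 by alkoxy-assisted cleavage of its C2–C3 bond to the titanium enolate/oxocarbenium 1,4-zwitterion 13, whose two ends are polarity-matched to the push–pull C2=C3 bond of the TiCl4-bound benzofuran ester 8 (C2 electrophilic, C3 nucleophilic), so that Mukaiyama–Michael attack of the enolate carbon on benzofuran C2 and collapse of the resulting ester enolate at C3 onto the tethered oxocarbenium carbon give 14, which loses ethanol by β-elimination to enone 15; the net event is a two-atom expansion of the four-membered ketone ring into the six-membered carbocycle across a dearomatised furan bond. The closest known reaction types are the Lewis acid-promoted formal [4+2] cycloadditions of 3-alkoxycyclobutanones with aldehydes, silyl enol ethers, allylsilanes and the C2=C3 bond of indoles, and the dearomative Diels–Alder reactions of 3-acylbenzofurans with 1-alkoxy-3-silyloxybutadienes; what is new is a benzofuran-3-carboxylate as the two-atom partner of the zwitterion. Only the carbocycle closes, by an intermolecular C–C bond formation followed by a 6-(enolexo)-exo-trig ionic ring closure, while the furan ring is kept and dearomatised. C4a and C9b are set together: their cis relation follows from suprafacial addition across the five-membered ring, and their absolute sense from the auxiliary, whose phenyl ring stacks over one face of the Lewis acid-bound s-cis C2=C3–C=O unit (carbonyl syn to C2–H, away from the peri C4–H) so that both bonds form on the open C2 Re face. The step needs regioselectivity (enolate carbon to C2, oxocarbenium carbon to C3), which the ester-induced polarisation secures whichever bond forms first, and chemoselectivity over Friedel–Crafts attack on the benzo ring, which the bromine and the ester disfavour. Base is excluded until the enone is reduced, since retro-oxa-Michael opening of 15 to a 4-aryl-cyclohexa-2,5-dienone would scramble C4a and C9b.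

Step 6
Reactants: 15 8-phenylmenthyl (4aR,9bS)-8-bromo-3-oxo-3,4,4a,9b-tetrahydrodibenzo[b,d]furan-9b-carboxylate
Product: 16 8-phenylmenthyl (4aR,9bS)-8-bromo-3-oxo-1,2,3,4,4a,9b-hexahydrodibenzo[b,d]furan-9b-carboxylate
Conditions: H2 (1–3 atm), RhCl(PPh3)3 (10 mol%), benzene/EtOH, rt; chromatography and crystallisation to a single diastereomer
Reagents that add atoms: none
Why: Homogeneous rhodium-catalysed hydrogenation should saturate the disubstituted enone C1=C2 bond next to the quaternary carbon under neutral conditions, sparing the aryl bromide and removing the retro-oxa-Michael scrambling pathway; no new stereocentre forms and any minor diastereomer is removed here.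

Step 7
Reactants: 16 8-phenylmenthyl (4aR,9bS)-8-bromo-3-oxo-1,2,3,4,4a,9b-hexahydrodibenzo[b,d]furan-9b-carboxylate
Product: 17 8-phenylmenthyl (4aR,9bS)-8-bromo-3,3-(ethylenedioxy)-1,2,3,4,4a,9b-hexahydrodibenzo[b,d]furan-9b-carboxylate
Conditions: 1,2-bis(trimethylsilyloxy)ethane, TMSOTf (5 mol%), CH2Cl2, −78 to −20 °C; pyridine quench
Reagents that add atoms: 1,2-bis(trimethylsilyloxy)ethane, C[Si](C)(C)OCCO[Si](C)(C)C
Why: Silyl triflate-catalysed aprotic ketalisation at low temperature masks the ketone, so that the β-aryloxy group cannot be eliminated and the ketone cannot be attacked in the later hydride and base steps.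

Step 8
Reactants: 17 8-phenylmenthyl (4aR,9bS)-8-bromo-3,3-(ethylenedioxy)-1,2,3,4,4a,9b-hexahydrodibenzo[b,d]furan-9b-carboxylate
Product: 18 [(4aR,9bR)-8-bromo-3,3-(ethylenedioxy)-1,2,3,4,4a,9b-hexahydrodibenzo[b,d]furan-9b-yl]methanol
Conditions: LiAlH4, THF, 0 °C to rt; H2O/aq NaOH work-up
Reagents that add atoms: none
Why: Hydride reduction of the hindered ester gives the neopentyl alcohol and releases the auxiliary for recovery; the ketal and, at this temperature, the aryl bromide are inert (the descriptor at C9b changes only by priority).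

Step 9
Reactants: 19 tert-butyl N-(4-aminobutyl)carbamate; 20 2-(diethoxyphosphoryl)acetic acid
Product: 21 tert-butyl N-{4-[2-(diethoxyphosphoryl)acetamido]butyl}carbamate
Conditions: DCC, HOBt (cat.), CH2Cl2, 0 °C to rt
Reagents that add atoms: none
Why: Carbodiimide amide coupling places the phosphonoacetyl group on the nitrogen of the four-carbon arm.

Step 10
Reactants: 21 tert-butyl N-{4-[2-(diethoxyphosphoryl)acetamido]butyl}carbamate
Product: 22 N-(4-aminobutyl)-2-(diethoxyphosphoryl)acetamide hydrochloride
Conditions: 4 M HCl in 1,4-dioxane, rt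
Reagents that add atoms: hydrogen chloride, Cl
Why: Acidolysis of the tert-butyl carbamate frees the primary amine as its salt; the phosphonoacetamide is stable to anhydrous acid.

Step 11
Reactants: 22 N-(4-aminobutyl)-2-(diethoxyphosphoryl)acetamide hydrochloride; 23 acrylonitrile
Product: 25 tert-butyl N-(2-cyanoethyl)-N-{4-[2-(diethoxyphosphoryl)acetamido]butyl}carbamate, via cyanoethylamine 24 (not isolated)
Conditions: Et3N, 23 (1.05 equiv), MeOH, rt; then Boc2O, rt
Reagents that add atoms: di-tert-butyl dicarbonate, CC(C)(C)OC(=O)OC(=O)OC(C)(C)C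
Why: Aza-Michael mono-cyanoethylation of the primary amine at room temperature builds the three-carbon arm, and carbamoylation of the new secondary amine in the same flask prevents a second addition.

Step 12
Reactants: 25 tert-butyl N-(2-cyanoethyl)-N-{4-[2-(diethoxyphosphoryl)acetamido]butyl}carbamate
Product: 26 tert-butyl N-(3-aminopropyl)-N-{4-[2-(diethoxyphosphoryl)acetamido]butyl}carbamate
Conditions: H2 (4 atm), Raney Ni, 7 M NH3 in MeOH, rt
Reagents that add atoms: none
Why: Catalytic hydrogenation of the nitrile in ammonia gives the primary amine without secondary-amine formation; carbamate, amide and phosphonate are inert.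

Step 13
Reactants: 26 tert-butyl N-(3-aminopropyl)-N-{4-[2-(diethoxyphosphoryl)acetamido]butyl}carbamate; 27 acryloyl chloride
Product: 28 tert-butyl N-(3-acrylamidopropyl)-N-{4-[2-(diethoxyphosphoryl)acetamido]butyl}carbamate
Conditions: Et3N, CH2Cl2, −78 to 0 °C
Reagents that add atoms: none
Why: N-Acylation of the only free amine is much faster at low temperature than conjugate addition to the acryloyl unit.

Step 14
Reactants: 18 [(4aR,9bR)-8-bromo-3,3-(ethylenedioxy)-1,2,3,4,4a,9b-hexahydrodibenzo[b,d]furan-9b-yl]methanol; 28 tert-butyl N-(3-acrylamidopropyl)-N-{4-[2-(diethoxyphosphoryl)acetamido]butyl}carbamate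
Product: 29 tert-butyl N-{3-[(E)-3-((4aR,9bR)-3,3-(ethylenedioxy)-9b-(hydroxymethyl)-1,2,3,4,4a,9b-hexahydrodibenzo[b,d]furan-8-yl)acrylamido]propyl}-N-{4-[2-(diethoxyphosphoryl)acetamido]butyl}carbamate
Conditions: Pd(OAc)2 (5 mol%), P(o-tol)3 (12 mol%), Et3N, DMF, 100 °C
Reagents that add atoms: none
Why: Heck reaction of the unhindered aryl bromide with the terminal acrylamide gives the (E)-cinnamamide by syn insertion and syn β-hydride elimination; the alcohol, ketal, carbamate and phosphonate tolerate the conditions.

Step 15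
Reactants: 29 tert-butyl N-{3-[(E)-3-((4aR,9bR)-3,3-(ethylenedioxy)-9b-(hydroxymethyl)-1,2,3,4,4a,9b-hexahydrodibenzo[b,d]furan-8-yl)acrylamido]propyl}-N-{4-[2-(diethoxyphosphoryl)acetamido]butyl}carbamate
Product: 30 tert-butyl N-{3-[(E)-3-((4aR,9bS)-3,3-(ethylenedioxy)-9b-formyl-1,2,3,4,4a,9b-hexahydrodibenzo[b,d]furan-8-yl)acrylamido]propyl}-N-{4-[2-(diethoxyphosphoryl)acetamido]butyl}carbamate
Conditions: 1,1,1-triacetoxy-1,1-dihydro-1,2-benziodoxol-3(1H)-one (DMP), CH2Cl2, 0 °C to rt
Reagents that add atoms: none
Why: Hypervalent-iodine oxidation of the neopentyl alcohol stops at the aldehyde, which has no α-hydrogen and so cannot epimerise or enolise.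

Step 16
Reactants: 30 tert-butyl N-{3-[(E)-3-((4aR,9bS)-3,3-(ethylenedioxy)-9b-formyl-1,2,3,4,4a,9b-hexahydrodibenzo[b,d]furan-8-yl)acrylamido]propyl}-N-{4-[2-(diethoxyphosphoryl)acetamido]butyl}carbamate
Product: 31 N-Boc, 3,3-ethylenedioxy-protected macrocycle (4aR,9bS; both C=C E)
Conditions: LiCl, DBU, MeCN, rt, slow addition to about 1 mM
Reagents that add atoms: none
Why: Intramolecular Horner–Wadsworth–Emmons olefination of the lithium-chelated phosphonoacetamide anion with the non-enolisable aldehyde should close the 20-membered ring at high dilution and give the (E)-acrylamide under thermodynamic control of the oxaphosphetane.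

Step 17
Reactants: 31 N-Boc, 3,3-ethylenedioxy-protected macrocycle
Product: 32 the target, (4aR,9bS)-macrocyclic spermidine bis-(E)-acrylamide of 1,2,4,4a-tetrahydrodibenzo[b,d]furan-3(9bH)-one
Conditions: 3 M aq HCl, THF, rt; then aq NaHCO3
Reagents that add atoms: water, O
Why: Aqueous acid cleaves the tert-butyl carbamate and hydrolyses the dioxolane in one operation; the stereocentres are safe because retro-oxa-Michael opening of the saturated β-aryloxy ketone can only re-close to the same cis-fused ring.

**Compound list**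

1 | 5-bromo-2-hydroxybenzaldehyde | O=Cc1cc(Br)ccc1O | starting material
2 | ethyl diazoacetate | CCOC(=O)C=[N+]=[N-] | starting material
3 | ethyl 5-bromo-2-hydroxy-2,3-dihydrobenzofuran-3-carboxylate (hemiacetal, diastereomer mixture) | CCOC(=O)C1C(O)Oc2ccc(Br)cc21 | intermediate
4 | ethyl 5-bromobenzofuran-3-carboxylate | CCOC(=O)c1coc2ccc(Br)cc12 | intermediate
5 | 5-bromobenzofuran-3-carboxylic acid | OC(=O)c1coc2ccc(Br)cc12 | intermediate
6 | (−)-8-phenylmenthol, (1R,2S,5R)-5-methyl-2-(2-phenylpropan-2-yl)cyclohexan-1-ol | O[C@@H]1C[C@H](C)CC[C@H]1C(C)(C)c1ccccc1 | starting material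
7 | 5-bromobenzofuran-3-carbonyl chloride | ClC(=O)c1coc2ccc(Br)cc12 | intermediate
8 | (1R,2S,5R)-5-methyl-2-(2-phenylpropan-2-yl)cyclohexyl 5-bromobenzofuran-3-carboxylate | O=C(O[C@@H]1C[C@H](C)CC[C@H]1C(C)(C)c1ccccc1)c1coc2ccc(Br)cc12 | intermediate
9 | acetyl chloride | CC(=O)Cl | starting material
10 | ethyl vinyl ether | CCOC=C | starting material
11 | ketene | C=C=O | intermediate
12 | 3-ethoxycyclobutan-1-one | CCOC1CC(=O)C1 | intermediate
13 | ethyl(3-oxidobut-3-en-1-ylidene)oxonium, the 1,4-zwitterion (titanium-bound in the flask, drawn metal-free) | C=C([O-])CC=[O+]CC | intermediate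
14 | 8-phenylmenthyl (4aR,9bR)-8-bromo-1-ethoxy-3-oxo-1,2,3,4,4a,9b-hexahydrodibenzo[b,d]furan-9b-carboxylate (C1 epimers) | O=C1CC(OCC)[C@]2(C(=O)O[C@@H]3C[C@H](C)CC[C@H]3C(C)(C)c4ccccc4)c5cc(Br)ccc5O[C@@H]2C1 | intermediate
15 | 8-phenylmenthyl (4aR,9bS)-8-bromo-3-oxo-3,4,4a,9b-tetrahydrodibenzo[b,d]furan-9b-carboxylate | O=C1C=C[C@]2(C(=O)O[C@@H]3C[C@H](C)CC[C@H]3C(C)(C)c4ccccc4)c5cc(Br)ccc5O[C@@H]2C1 | intermediate
16 | 8-phenylmenthyl (4aR,9bS)-8-bromo-3-oxo-1,2,3,4,4a,9b-hexahydrodibenzo[b,d]furan-9b-carboxylate | O=C1CC[C@]2(C(=O)O[C@@H]3C[C@H](C)CC[C@H]3C(C)(C)c4ccccc4)c5cc(Br)ccc5O[C@@H]2C1 | intermediate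
17 | 8-phenylmenthyl (4aR,9bS)-8-bromo-3,3-(ethylenedioxy)-1,2,3,4,4a,9b-hexahydrodibenzo[b,d]furan-9b-carboxylate | C1COC2(O1)CC[C@]3(C(=O)O[C@@H]4C[C@H](C)CC[C@H]4C(C)(C)c5ccccc5)c6cc(Br)ccc6O[C@@H]3C2 | intermediate
18 | [(4aR,9bR)-8-bromo-3,3-(ethylenedioxy)-1,2,3,4,4a,9b-hexahydrodibenzo[b,d]furan-9b-yl]methanol | C1COC2(O1)CC[C@]3(CO)c4cc(Br)ccc4O[C@@H]3C2 | intermediate
19 | tert-butyl N-(4-aminobutyl)carbamate | CC(C)(C)OC(=O)NCCCCN | starting material
20 | 2-(diethoxyphosphoryl)acetic acid | CCOP(=O)(CC(=O)O)OCC | starting material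
21 | tert-butyl N-{4-[2-(diethoxyphosphoryl)acetamido]butyl}carbamate | CC(C)(C)OC(=O)NCCCCNC(=O)CP(=O)(OCC)OCC | intermediate
22 | N-(4-aminobutyl)-2-(diethoxyphosphoryl)acetamide hydrochloride | Cl.NCCCCNC(=O)CP(=O)(OCC)OCC | intermediate
23 | acrylonitrile | C=CC#N | starting material
24 | N-{4-[(2-cyanoethyl)amino]butyl}-2-(diethoxyphosphoryl)acetamide | N#CCCNCCCCNC(=O)CP(=O)(OCC)OCC | intermediate
25 | tert-butyl N-(2-cyanoethyl)-N-{4-[2-(diethoxyphosphoryl)acetamido]butyl}carbamate | N#CCCN(C(=O)OC(C)(C)C)CCCCNC(=O)CP(=O)(OCC)OCC | intermediate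
26 | tert-butyl N-(3-aminopropyl)-N-{4-[2-(diethoxyphosphoryl)acetamido]butyl}carbamate | NCCCN(C(=O)OC(C)(C)C)CCCCNC(=O)CP(=O)(OCC)OCC | intermediate
27 | acryloyl chloride | C=CC(=O)Cl | starting material
28 | tert-butyl N-(3-acrylamidopropyl)-N-{4-[2-(diethoxyphosphoryl)acetamido]butyl}carbamate | C=CC(=O)NCCCN(C(=O)OC(C)(C)C)CCCCNC(=O)CP(=O)(OCC)OCC | intermediate
29 | tert-butyl N-{3-[(E)-3-((4aR,9bR)-3,3-(ethylenedioxy)-9b-(hydroxymethyl)-1,2,3,4,4a,9b-hexahydrodibenzo[b,d]furan-8-yl)acrylamido]propyl}-N-{4-[2-(diethoxyphosphoryl)acetamido]butyl}carbamate | C1COC2(O1)CC[C@]3(CO)c4cc(/C=C/C(=O)NCCCN(C(=O)OC(C)(C)C)CCCCNC(=O)CP(=O)(OCC)OCC)ccc4O[C@@H]3C2 | intermediate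
30 | tert-butyl N-{3-[(E)-3-((4aR,9bS)-3,3-(ethylenedioxy)-9b-formyl-1,2,3,4,4a,9b-hexahydrodibenzo[b,d]furan-8-yl)acrylamido]propyl}-N-{4-[2-(diethoxyphosphoryl)acetamido]butyl}carbamate | C1COC2(O1)CC[C@]3(C=O)c4cc(/C=C/C(=O)NCCCN(C(=O)OC(C)(C)C)CCCCNC(=O)CP(=O)(OCC)OCC)ccc4O[C@@H]3C2 | intermediate
31 | N-Boc, 3,3-ethylenedioxy-protected macrocycle, (4aR,9bS), both acrylamide C=C bonds E, Boc on the central spermidine nitrogen | C1COC2(O1)CC[C@]34/C=C/C(=O)NCCCCN(C(=O)OC(C)(C)C)CCCNC(=O)/C=C/c5ccc(c3c5)O[C@@H]4C2 | intermediate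
32 | target: (4aR,9bS)-1,2,4,4a-tetrahydrodibenzo[b,d]furan-3(9bH)-one bridged from C9b to C8 by two (E)-acrylamides and spermidine (C9b acryloyl on the aminobutyl nitrogen, C8 acryloyl on the aminopropyl nitrogen) | O=C1CC[C@]23/C=C/C(=O)NCCCCNCCCNC(=O)/C=C/c4ccc(c2c4)O[C@@H]3C1 | target

**Step count and risks**

Total step count: 17. Longest linear sequence: 11 steps (steps 1–3, 5–8, 14–17). Step 4 and steps 9–13 are side branches.

Steps most likely to fail:

Step 5. The zwitterion may be consumed by self-condensation or by collapse to the open-chain β-ethoxy enone faster than it is captured by the weakly polarised benzofuran bond. The facial bias of the auxiliary may be low, and the enone may epimerise by retro-oxa-Michael opening before it is reduced. The fallback uses known chemistry and sets out from ester F6, made from 5 by the method of step 3 with 8-phenylmenthol in the enantiomer that leads here to the 4aR,9bS series: a thermal, high-pressure (about 12–15 kbar, toluene) dearomative Diels–Alder reaction of F6 with commercial (E)-1-methoxy-3-(trimethylsilyloxy)buta-1,3-diene should give the silyl enol ether cycloadduct F1, on the face left open by the auxiliary. Brief treatment with dilute HCl in THF hydrolyses the silyl enol ether and eliminates methanol to give enone F7, which is treated as in steps 6–8, and the route is rejoined at 18.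

Step 16. Oligomerisation may outrun ring closure because the aldehyde is neopentyl and the seco chain must fold around two E-alkenes. The fallback exchanges the order of the two olefin-forming events and sets out from 18. Oxidation of 18 with DMP gives the bromo aldehyde F2. Intermolecular Horner–Wadsworth–Emmons olefination of F2 with 28 (LiCl, DBU, MeCN) gives the open-chain aryl bromide acrylamide F3. An intramolecular Heck macrocyclisation (Pd(OAc)2, P(o-tol)3, Et3N, DMF, high dilution, 100 °C) then closes the ring at the aryl–vinyl bond, and the route is rejoined at 31.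

Step 14. The catalyst may be slowed by chelation to the phosphonoacetamide and amide groups of 28, and the acrylamide may polymerise at 100 °C before coupling. The fallback builds the cinnamamide by amide formation instead and sets out from 18. A Heck reaction of 18 with methyl acrylate gives the methyl cinnamate F4. Saponification (LiOH, THF/H2O) gives the cinnamic acid F5. Carbodiimide coupling of F5 with amine 26 (EDC, HOBt, CH2Cl2) rejoins the route at 29.

Further compounds
F1 | step 5 | 8-phenylmenthyl (4aR,9bS)-8-bromo-1-methoxy-3-(trimethylsilyloxy)-1,4,4a,9b-tetrahydrodibenzo[b,d]furan-9b-carboxylate (C1 epimers; the structures of F1, F6 and F7 do not show the hand of the auxiliary) | C[Si](C)(C)OC1=CC(OC)[C@]2(C(=O)OC3CC(C)CCC3C(C)(C)c4ccccc4)c5cc(Br)ccc5O[C@@H]2C1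
F2 | step 16 | (4aR,9bS)-8-bromo-3,3-(ethylenedioxy)-1,2,3,4,4a,9b-hexahydrodibenzo[b,d]furan-9b-carbaldehyde | C1COC2(O1)CC[C@]3(C=O)c4cc(Br)ccc4O[C@@H]3C2
F3 | step 16 | tert-butyl N-(3-acrylamidopropyl)-N-{4-[(E)-3-((4aR,9bS)-8-bromo-3,3-(ethylenedioxy)-1,2,3,4,4a,9b-hexahydrodibenzo[b,d]furan-9b-yl)acrylamido]butyl}carbamate | C1COC2(O1)CC[C@]3(/C=C/C(=O)NCCCCN(C(=O)OC(C)(C)C)CCCNC(=O)C=C)c4cc(Br)ccc4O[C@@H]3C2
F4 | step 14 | methyl (E)-3-[(4aR,9bR)-3,3-(ethylenedioxy)-9b-(hydroxymethyl)-1,2,3,4,4a,9b-hexahydrodibenzo[b,d]furan-8-yl]acrylate | C1COC2(O1)CC[C@]3(CO)c4cc(/C=C/C(=O)OC)ccc4O[C@@H]3C2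
F5 | step 14 | (E)-3-[(4aR,9bR)-3,3-(ethylenedioxy)-9b-(hydroxymethyl)-1,2,3,4,4a,9b-hexahydrodibenzo[b,d]furan-8-yl]acrylic acid | C1COC2(O1)CC[C@]3(CO)c4cc(/C=C/C(=O)O)ccc4O[C@@H]3C2
F6 | step 5 | 8-phenylmenthyl 5-bromobenzofuran-3-carboxylate (enantiopure) | O=C(OC1CC(C)CCC1C(C)(C)c1ccccc1)c1coc2ccc(Br)cc12
F7 | step 5 | 8-phenylmenthyl (4aR,9bS)-8-bromo-3-oxo-3,4,4a,9b-tetrahydrodibenzo[b,d]furan-9b-carboxylate (auxiliary as in F6) | O=C1C=C[C@]2(C(=O)OC3CC(C)CCC3C(C)(C)c4ccccc4)c5cc(Br)ccc5O[C@@H]2C1
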